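The runs stem from a simulated flask with made-up constants; scatter was added.

If you want a quick number for the three flasks at 12 h, take your hunch that ochre wins by heat and put a ceiling on it.

| setting | summer | noon | midnight | teal | violet | ochre |
|---|---|---|---|---|---|---|
| substrate | 5 mM | 7.5 mM | 10 mM | 10 mM | 10 mM | 10 mM |
| first nucleophile | 1.5 equiv | 1.5 equiv | 1.5 equiv | 1.50 equiv | 1.50 equiv | 1.50 equiv |
| second nucleophile | 4 equiv | 4 equiv | 8 equiv | 4.00 equiv | 4.00 equiv | 4.00 equiv |
| temperature | −15 °C | 18 °C | −15 °C | −30 °C | 0 °C | 30 °C |
| remark | run made earlier | run made earlier | run made earlier |  |  |  |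
| time |  |  |  | 12 h | 12 h | 12 h |

summer run (percent of the substrate charged)

| time / h | target / % |
|---|---|
| 0.500 | 1 |
| 1.00 | 0 |
| 1.33 | 1 |
| 2.00 | 1 |
| 2.50 | 0 |
| 3.00 | 1 |
| 4.00 | 0 |

noon run (percent of the substrate charged)

| time / min | target / % |
|---|---|
| 2.50 | 3 |
| 6.00 | 4 |
| 12.0 | 2 |
| 15.0 | 5 |
| 20.0 | 6 |
| 30.0 | 11 |
| 40.0 | 12 |

midnight run (percent of the substrate charged)

| time / h | target / % |
|---|---|
| 0.667 | 1 |
| 1.33 | 0 |
| 2.00 | 3 |
| 3.00 | 0 |
| 4.00 | 2 |

(each reading ± 1.5 percentage points)

- the earlier runs were read with a standard deviation of 1.5 percentage points
- a reading or a percentage of target counts all its forms, free or not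

* the flask with the highest amount of target, in percent of the substrate charged ("all alike" if they lie within 1.5 percentage points) (teal / violet / ochre / all alike)
* final target, as a percentage of the substrate charged, in teal
* final target, as a percentage of the substrate charged, in violet
* final target, as a percentage of the substrate charged, in ochre

Target is the one thing read, so this is my supposition: both nucleophiles compete for the same activated substrate and trap it equally well, a selectivity factor of one, and capture by the first gives target. That caps target at 27.3%, the capture share: equivalents of first nucleophile over the equivalents of both.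

Now the two ends. The noon run read 12% at 40.0 min, a pace of 0.180 /h as a fraction of the charge. With that share, substrate clears in about 1.52 h, and ochre is hotter than noon, so I put ochre on the ceiling. At the cold end, the summer run read 1% at 3.00 h, within its scatter. Carried to 12 h, that gives 4.00%, an upper figure for teal, which is colder than summer. Violet joins the two ends somewhere below the ceiling. My commitment is ochre on top at the capture share.

The forecast puts teal at 0.5%, violet at 20% and ochre at 72%, above my ceiling: “Ochre should still be highest.”

The flasks give teal 0.452%, violet 18.6% and ochre 0.0507%, so violet leads.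

    substrate → intermediate (k = 0.00160 /min, Ea = 79.0 kJ/mol)
    first nucleophile + intermediate → target (k = 7.50 /M/min, Ea = 56.0 kJ/mol)
    second nucleophile + intermediate → other capture product (k = 5.70 /M/min, Ea = 55.0 kJ/mol)
    crystals ⇌ target, rate k4*(cs4 - [target]) while solid is left; crystals form when [target] > cs4 (solubility = 0.280 mM, k = 0.0130 /min)
    second nucleophile + target → over-reaction product (k = 0.0330 /M/min, Ea = 68.0 kJ/mol)
    (constants at 0 °C)

My ceiling failed in ochre, even though ochre's final target of 0.0507% lies far under it. With 0% of its substrate left, ochre holds target plus over-reaction product at 33.6%, against my 27.3%. Taking the over-reaction step out of ochre lifts its target from 0.0507% to 33.3%. The neighbour of ochre charged with 1.00 equiv of second nucleophile has a capture share of 60.0%; it holds target plus over-reaction product at 66.5%, with 46.3% of that as target.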